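The number I begin with is 12.7 %, the product read in the south-east run at 5.00 h, since cedar at 0.40 M stands close to that run's 0.33 M.

| flask | starting material | gas | remark | time |
|---|---|---|---|---|
| north-east | 0.016 M | 44 mM (held) | run made earlier |  |
| south-east | 0.33 M | 44 mM (held) | run made earlier |  |
| birch | 0.20 M | 44 mM (held) |  | 5.0 h |
| larch | 0.025 M | 44 mM (held) |  | 5.0 h |
| alder | 0.15 M | 44 mM (held) |  | 5.0 h |
| cedar | 0.40 M | 44 mM (held) |  | 5.0 h |
| elm | 0.30 M | 44 mM (held) |  | 5.0 h |
| ash | 0.10 M | 44 mM (held) |  | 5.0 h |

| run | time / h | product / % |
|---|---|---|
| north-east | 1.00 | 11.0 |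
| north-east | 2.00 | 21.2 |
| north-east | 3.00 | 24.0 |
| north-east | 4.00 | 25.5 |
| north-east | 5.00 | 27.4 |
| south-east | 0.417 | 1.1 |
| south-east | 0.833 | 2.5 |
| south-east | 1.33 | 3.7 |
| south-east | 2.50 | 7.1 |
| south-east | 5.00 | 12.7 |

(each reading ± 0.5 percentage points)

- the analysis behind the earlier runs scatters by 0.5 percentage points, standard deviation
- at the start none of the gas is in solution

- all flasks from highest to lowest amount of product, in percent of the starting material charged, at 5.0 h (birch / larch / alder / cedar / elm / ash)
- the amount of product, in percent of the starting material charged of the flask you put first, at 5.0 h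
- the amount of product, in percent of the starting material charged of the flask you put last, at 5.0 h

From north-east to south-east the last reading of product falls from 27.4 % to 12.7 % of the charge, yet c(product) rises from 4.38 mM to 41.9 mM. I take both trends to hold across these flasks, so I order them by rising charge, with larch first and cedar last. The first trend gives the upper bounds: 12.7 % for cedar and 27.4 % for larch. The second gives the lower bounds: cedar makes at least 41.9 mM, which is 10.5 % of its charge, and larch is held likewise at 17.5 %.

To tighten these, I treat larch and cedar each as a small correction to its nearest run. I call the drag 13.5 L mol⁻¹: the rise in the reciprocal of the product fraction per unit of charge, read between the two runs. Adding drag times the difference in charge to south-east's reciprocal gives cedar 11.3 %, and the same step from north-east gives larch 26.5 %. That straight line is my assumption, not a bound.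

The forecast gives larch > ash > alder > birch > elm > cedar, with larch at 27 % and cedar at 10.9 %, both inside my brackets, and it assumes that “the break occurs at a fixed fraction”.

The flasks give larch > ash > alder > birch > elm > cedar, with larch at 26.9 % and cedar at 10.7 %.

    starting material + partner → intermediate B (k = 0.590 L mol⁻¹ min⁻¹)
    starting material + partner → product (k = 0.350 L mol⁻¹ min⁻¹)
    starting material ⇌ intermediate A (K = 3.10, k = 0.00750 min⁻¹)
    partner + intermediate B ⇌ intermediate C (K = 40.0 L mol⁻¹, k = 0.750 L mol⁻¹ min⁻¹)
    intermediate C → decomposed reagent (k = 0.00460 min⁻¹)
    gas ⇌ partner, rate k6*(csat - [partner]) (kL = 0.0110 min⁻¹)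

Between larch and cedar, the drag now reads 14.9 L mol⁻¹. Carried from larch to its neighbour charged with 0.062 M, this drag gives 23.5 %. That neighbour flask gives 24.6 %, more than the line, and at that time its intermediate A stands at 31.6 %, more than its product.

The numbers in the tables stem from a simulated flask for an exercise; noise was put on by code.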